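(Readings and results were computed from invented constants; noise was put on by code.)

In a one-step world a flask of substrate and enzyme ends as target whatever the charge, and the charge moves the clock and nothing else. This flask has a second step, substrate + target to side product, so a unit of substrate has two possible ends and the split can move with the substrate charge c.

| setting | Tuesday's | Saturday's | Monday's | autumn | spring | noon | winter |
|---|---|---|---|---|---|---|---|
| substrate | 0.056 M | 0.15 M | 0.38 M | 0.050 M | 0.10 M | 0.20 M | 0.40 M |
| enzyme | 2.2 µM | 2.2 µM | 2.2 µM | 2.2 µM | 2.2 µM | 2.2 µM | 2.2 µM |
| remark | run made earlier | run made earlier | run made earlier |  |  |  |  |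
| time |  |  |  | 10 min | 10 min | 10 min | 10 min |

| run | time / min | target / % | side product / % |
|---|---|---|---|
| Tuesday's | 0.833 | 97.7 | 0.8 |
| Tuesday's | 1.50 | 98.4 | 1.5 |
| Tuesday's | 3.00 | 97.8 | 1.7 |
| Tuesday's | 5.00 | 98.2 | 0.7 |
| Tuesday's | 10.0 | 98.7 | 2.0 |
| Saturday's | 2.00 | 92.2 | 7.2 |
| Saturday's | 4.00 | 93.2 | 6.4 |
| Saturday's | 6.00 | 92.9 | 7.5 |
| Saturday's | 8.00 | 94.1 | 6.5 |
| Saturday's | 10.0 | 93.3 | 7.7 |
| Monday's | 0.833 | 65.5 | 17.7 |
| Monday's | 1.50 | 69.6 | 23.1 |
| Monday's | 3.00 | 73.2 | 27.6 |
| Monday's | 5.00 | 73.1 | 27.0 |
| Monday's | 10.0 | 73.0 | 27.6 |

(readings scatter by 0.5 percentage points)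

- a species is counted by the substrate in it: one side product counts as two
- what may be going on: substrate + enzyme -> target + enzyme; substrate + target -> side product
- "hardly changes" means that all values lie within two and a half points (for a concentration: within two and a half percent of the largest)

- share of target in all that became target or side product for autumn, spring, noon, winter, in this order
- how the row runs (falls all the way / rises, then falls / falls, then rises / rises all the way / hardly changes)

I look at time first. Monday's run has a larger charge than Tuesday's and Saturday's, and its target reads 73.2% at 3.00 min and 73.0% at 10.0 min. Tuesday's and Saturday's readings show no trend from their first point. So I expect the four flasks to have finished by 10 min, and what I need is the final split.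

I measure that split by the final odds ρ: side product over target, both counted in substrate and averaged over the flat readings. Saturday's run gives ρ = 0.0758 and Monday's gives 0.375.

Suppose ρ follows a power of the charge, ρ ∝ cⁿ. The two runs then give n = 1.72, and this order of the odds in the charge is the quantity I carry. For small odds and a fixed first-order enzyme constant, n equals one. This reading stands higher, so I carry it as a reading and commit to no mechanism.

Tuesday's run played no part in n, so it can test it. The power law predicts ρ = 0.0139 at its charge, and its five readings give 0.0137.

The target share is 1/(1 + ρ), so from Saturday's odds I reckon 98.9%, 96.4%, 88.9% and 71.0%. My row falls at each step.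

The forecast reads 98.6%, 96.2%, 89.2% and 71.1%, a row that falls all the way, stands 0.30 percentage points above mine at noon, and says “The target share therefore falls throughout.”

The flasks give 99.1%, 96.7%, 88.9% and 71.4%: the row falls all the way.

    substrate + enzyme → target + enzyme, rate k1*[substrate]*[enzyme]/(1 + ([substrate]/Km1) + ([target]/Kp1)) (0.110 M, 0.420 mM, k = 5.50 × 10⁶ M⁻¹ s⁻¹)
    substrate + target → side product (k = 0.0270 M⁻¹ s⁻¹)

Carried with n, spring's simulated odds give autumn 99.0% against 99.1%, and noon's simulated odds give winter 70.9% against 71.4%. In autumn, at 0.0326 min, the enzyme step uses substrate 300 times as fast as the side step. Half of the enzyme step's turnover in that flask is done by 1.96 s, far sooner than the half-life of substrate by the side step at that moment, 17 min.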